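**Retrosynthetic overview**

- The target is read as the 2,3-trans-3,4-cis (2R,3S,4S) flavan-3,4-diol 3-O-gallate. It is disconnected to its hepta-O-benzyl ether, whose gallate is placed on the equatorial O3 of a 3,4-cis-diol released from a cyclic phenylboronate.
- The boronate-bridged flavan is cut at C4–C4a, O1–C2 and both B–O bonds, giving 3,5-bis(benzyloxy)phenol, PhB(OH)2 and a (2R,3S)-trans-aryl glycidic aldehyde.
- The epoxy aldehyde comes from aminocatalytic epoxidation of the E-cinnamaldehyde, made by Wittig homologation of 3,4-bis(benzyloxy)benzaldehyde.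
- Ring order: rings A and B and the galloyl ring are bought as arenes; the oxirane forms in step 2; in step 3 a transient benzodioxaborin, then pyran ring C and the dioxaborolane form in one flask; the dioxaborolane is removed in step 4.
- Stereocentres: C3 and C2 come from the epoxide (C2 by inversion); C4 comes from Felkin-type addition, backed by the cis-boronate as thermodynamic sink.

Assumption: compounds 1, 2, 5 and 8 and the (R)-diarylprolinol silyl ether catalyst are taken as bought.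

**Route**

Step 1
Reactants: 1 3,4-bis(benzyloxy)benzaldehyde; 2 (triphenylphosphoranylidene)acetaldehyde
Product: 3 (E)-3-[3,4-bis(benzyloxy)phenyl]prop-2-enal
Conditions: 2 (1.2 equiv), toluene, 90 °C, 16 h
Reagents that add atoms: none
Why: Wittig olefination with a carbonyl-stabilised ylide gives the E-enal selectively; no stereocentre is formed.

Step 2
Reactants: 3 (E)-3-[3,4-bis(benzyloxy)phenyl]prop-2-enal
Product: 4 (2R,3S)-3-[3,4-bis(benzyloxy)phenyl]oxirane-2-carbaldehyde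
Conditions: (R)-2-{bis[3,5-bis(trifluoromethyl)phenyl](trimethylsilyloxy)methyl}pyrrolidine (10 mol %), 35% aq H2O2 (1.3 equiv), CH2Cl2, rt; water wash, crude used at once
Reagents that add atoms: hydrogen peroxide, OO
Why: Aminocatalytic (Jørgensen-type iminium/enamine) epoxidation: hydroperoxide adds to the E-iminium and the resulting enamine closes on oxygen, both on the face left open by the C(Ar)2OSiMe3 arm, which by this shielding model gives the trans-(2R,3S) epoxide with the (R)-catalyst.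

Step 3
Reactants: 4 (2R,3S)-3-[3,4-bis(benzyloxy)phenyl]oxirane-2-carbaldehyde; 5 3,5-bis(benzyloxy)phenol
Product: 7 cyclic phenylboronate (3aS,4R,9bS)-7,9-bis(benzyloxy)-4-[3,4-bis(benzyloxy)phenyl]-2-phenyl-3a,9b-dihydro-4H-[1,3,2]dioxaborolo[4,5-c]chromene, via benzodioxaborin epoxide 6 (not isolated)
Conditions: 4 (1.2 equiv), PhB(OH)2 (1.1 equiv), EtCO2H (20 mol %), 4 Å MS, toluene, rt → 45 °C
Reagents that add atoms: phenylboronic acid, OB(O)c1ccccc1
Why: Proposed new method: PhB(OH)2 esterifies the phenol and delivers the boron-bound aldehyde to the ortho carbon through a six-membered transition state (Nagata-type ortho-hydroxyalkylation, the closest known reaction, which stops at benzodioxaborin 6), the arene adding anti to the epoxide C–O bond (polar Felkin–Anh) to set C4 as S; acid-mediated B–OAr exchange then lets boron chelate O4 and the epoxide oxygen, activating the electron-rich benzylic C–O bond so that the freed phenol oxygen opens it 6-endo with inversion (as in known acid-catalysed epoxide-opening cyclisations to 2,3-trans-flavan-3-ols; sets C2 as R, C3 is retained), and boron ends as the dioxaborolane across cis O3/O4, a sink into which any 4-epimer can drain by reversible ionisation of the 2,4,6-trioxygenated benzylic C4–O bond.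

Step 4
Reactants: 7 cyclic phenylboronate (3aS,4R,9bS)-7,9-bis(benzyloxy)-4-[3,4-bis(benzyloxy)phenyl]-2-phenyl-3a,9b-dihydro-4H-[1,3,2]dioxaborolo[4,5-c]chromene; 8 3,4,5-tris(benzyloxy)benzoyl chloride
Product: 10 (2R,3S,4S)-5,7-bis(benzyloxy)-2-[3,4-bis(benzyloxy)phenyl]-4-hydroxychroman-3-yl 3,4,5-tris(benzyloxy)benzoate, via free cis-diol 9 (not isolated)
Conditions: (a) HN(CH2CH2OH)2 (1.05 equiv), Et2O–CH2Cl2, rt, filter, concentrate; (b) 8 (1.2 equiv), Ph2BOCH2CH2NH2 (10 mol %), i-Pr2NEt (1.5 equiv), MeCN–CH2Cl2, 0 °C → rt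
Reagents that add atoms: none
Why: Transesterification to the insoluble diethanolamine boronate frees the cis-diol, which the diarylborinic acid catalyst binds as a tetracoordinate borinate that is acylated at the equatorial, unhindered O3 and not at the pseudo-axial benzylic O4 crowded by the 5-benzyloxy group (borinic-acid-catalysed regioselective acylation of cis-1,2-diols); no stereocentre is touched.

Step 5
Reactants: 10 (2R,3S,4S)-5,7-bis(benzyloxy)-2-[3,4-bis(benzyloxy)phenyl]-4-hydroxychroman-3-yl 3,4,5-tris(benzyloxy)benzoate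
Product: 11 (2R,3S,4S)-2-(3,4-dihydroxyphenyl)-4,5,7-trihydroxychroman-3-yl 3,4,5-trihydroxybenzoate
Conditions: H2 (1 atm), Pd(OH)2/C (20 wt %), THF–EtOAc 1:1, rt; filter under Ar, evaporate below 30 °C, lyophilise
Reagents that add atoms: none
Why: Heterogeneous hydrogenolysis cleaves the seven aryl benzyl ethers much faster than the benzylic C4–OH, the C2–O1 bond or the aryl ester under neutral, non-protic conditions (as in catechin gallate syntheses), so the three stereocentres and the 3-O-gallate are kept.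

**Compound list**

1 | 3,4-bis(benzyloxy)benzaldehyde | O=Cc1ccc(OCc2ccccc2)c(OCc2ccccc2)c1 | starting material
2 | (triphenylphosphoranylidene)acetaldehyde | O=CC=P(c1ccccc1)(c1ccccc1)c1ccccc1 | starting material
3 | (E)-3-[3,4-bis(benzyloxy)phenyl]prop-2-enal | O=C/C=C/c1ccc(OCc2ccccc2)c(OCc2ccccc2)c1 | intermediate
4 | (2R,3S)-3-[3,4-bis(benzyloxy)phenyl]oxirane-2-carbaldehyde | O=C[C@@H]1O[C@H]1c1ccc(OCc2ccccc2)c(OCc2ccccc2)c1 | intermediate
5 | 3,5-bis(benzyloxy)phenol | Oc1cc(OCc2ccccc2)cc(OCc2ccccc2)c1 | starting material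
6 | (4S)-5,7-bis(benzyloxy)-4-{(2S,3S)-3-[3,4-bis(benzyloxy)phenyl]oxiran-2-yl}-2-phenyl-4H-1,3,2-benzodioxaborinine | c1ccccc1B1Oc2cc(OCc3ccccc3)cc(OCc3ccccc3)c2[C@H](O1)[C@@H]1O[C@H]1c1ccc(OCc2ccccc2)c(OCc2ccccc2)c1 | intermediate
7 | (3aS,4R,9bS)-7,9-bis(benzyloxy)-4-[3,4-bis(benzyloxy)phenyl]-2-phenyl-3a,9b-dihydro-4H-[1,3,2]dioxaborolo[4,5-c]chromene (3,4-O-phenylboranediyl derivative of diol 9) | c1ccccc1B1O[C@@H]2[C@@H](c3ccc(OCc4ccccc4)c(OCc4ccccc4)c3)Oc3cc(OCc4ccccc4)cc(OCc4ccccc4)c3[C@@H]2O1 | intermediate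
8 | 3,4,5-tris(benzyloxy)benzoyl chloride | O=C(Cl)c1cc(OCc2ccccc2)c(OCc2ccccc2)c(OCc2ccccc2)c1 | starting material
9 | (2R,3S,4S)-5,7-bis(benzyloxy)-2-[3,4-bis(benzyloxy)phenyl]chromane-3,4-diol | O[C@@H]1[C@@H](c2ccc(OCc3ccccc3)c(OCc3ccccc3)c2)Oc2cc(OCc3ccccc3)cc(OCc3ccccc3)c2[C@@H]1O | intermediate
10 | (2R,3S,4S)-5,7-bis(benzyloxy)-2-[3,4-bis(benzyloxy)phenyl]-4-hydroxychroman-3-yl 3,4,5-tris(benzyloxy)benzoate | O=C(O[C@@H]1[C@@H](c2ccc(OCc3ccccc3)c(OCc3ccccc3)c2)Oc2cc(OCc3ccccc3)cc(OCc3ccccc3)c2[C@@H]1O)c1cc(OCc2ccccc2)c(OCc2ccccc2)c(OCc2ccccc2)c1 | intermediate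
11 | (2R,3S,4S)-2-(3,4-dihydroxyphenyl)-4,5,7-trihydroxychroman-3-yl 3,4,5-trihydroxybenzoate | O=C(O[C@@H]1[C@@H](c2ccc(O)c(O)c2)Oc2cc(O)cc(O)c2[C@@H]1O)c1cc(O)c(O)c(O)c1 | target

**Totals**

Total step count: 5. Longest linear sequence: 5 steps (1 → 3 → 4 → 7 → 10 → 11).

**Steps most likely to fail and fallbacks**

Step 3 (the three-component cascade is untested). Risks are capture of a C4 cation by phenol 5, 5-exo instead of 6-endo epoxide opening, and loss of the 2,3-trans relationship. The fallback sets out from 4 and 5 and comes back at 9. Phenol 5 is converted with Ti(OiPr)4 (toluene, isopropanol stripped off) into its aryloxytitanium triisopropoxide and added to 4 in CH2Cl2 at −20 °C. This ortho-specific, non-chelating metal-phenoxide hydroxyalkylation gives, by Felkin–Anh addition, the erythro epoxy alcohol (S)-[2,4-bis(benzyloxy)-6-hydroxyphenyl]{(2S,3S)-3-[3,4-bis(benzyloxy)phenyl]oxiran-2-yl}methanol F1. A separate PPTS-catalysed 6-endo epoxide opening (CH2Cl2, 0 °C) then closes ring C to diol 9, which enters stage (b) of step 4. Here C4 is set kinetically, and C–C bond formation and ring closure are uncoupled.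

Step 4 (O3 versus O4 selectivity, acyl migration). The fallback sets out from 9 and comes back at 10, telling the two hydroxyls apart by oxidation state. MnO2 (CH2Cl2, rt) oxidises only the benzylic C4–OH to (2R,3R)-5,7-bis(benzyloxy)-2-[3,4-bis(benzyloxy)phenyl]-3-hydroxychroman-4-one F2. The one remaining hydroxyl is acylated with 8 (pyridine, DMAP cat., CH2Cl2, 0 °C) to (2R,3R)-5,7-bis(benzyloxy)-2-[3,4-bis(benzyloxy)phenyl]-4-oxochroman-3-yl 3,4,5-tris(benzyloxy)benzoate F3. LiBH(s-Bu)3 (THF, −78 °C) then attacks the ketone from the equatorial direction and gives the axial 4-OH cis to the equatorial 3-ester, which is 10.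

Step 5 (hydrogenolysis of the benzylic C4–OH, lability of the free leucocyanidin-type product). The fallback sets out from 10 and comes back at 11, masking the 4-OH before hydrogenolysis. Et3SiOTf and 2,6-lutidine (CH2Cl2, −78 °C) give (2R,3R,4S)-5,7-bis(benzyloxy)-2-[3,4-bis(benzyloxy)phenyl]-4-[(triethylsilyl)oxy]chroman-3-yl 3,4,5-tris(benzyloxy)benzoate F4. H2 with Pd(OH)2/C in EtOAc removes the seven benzyl groups to give (2R,3R,4S)-2-(3,4-dihydroxyphenyl)-5,7-dihydroxy-4-[(triethylsilyl)oxy]chroman-3-yl 3,4,5-trihydroxybenzoate F5. Et3N·3HF (THF, 0 °C) removes the silyl group under near-neutral conditions as the last event to give 11.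

**Further compounds**

F1 | step 3 | (S)-[2,4-bis(benzyloxy)-6-hydroxyphenyl]{(2S,3S)-3-[3,4-bis(benzyloxy)phenyl]oxiran-2-yl}methanol | Oc1cc(OCc2ccccc2)cc(OCc2ccccc2)c1[C@H](O)[C@@H]1O[C@H]1c1ccc(OCc2ccccc2)c(OCc2ccccc2)c1
F2 | step 4 | (2R,3R)-5,7-bis(benzyloxy)-2-[3,4-bis(benzyloxy)phenyl]-3-hydroxychroman-4-one | O[C@@H]1[C@@H](c2ccc(OCc3ccccc3)c(OCc3ccccc3)c2)Oc2cc(OCc3ccccc3)cc(OCc3ccccc3)c2C1=O
F3 | step 4 | (2R,3R)-5,7-bis(benzyloxy)-2-[3,4-bis(benzyloxy)phenyl]-4-oxochroman-3-yl 3,4,5-tris(benzyloxy)benzoate | O=C(O[C@@H]1[C@@H](c2ccc(OCc3ccccc3)c(OCc3ccccc3)c2)Oc2cc(OCc3ccccc3)cc(OCc3ccccc3)c2C1=O)c1cc(OCc2ccccc2)c(OCc2ccccc2)c(OCc2ccccc2)c1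
F4 | step 5 | (2R,3R,4S)-5,7-bis(benzyloxy)-2-[3,4-bis(benzyloxy)phenyl]-4-[(triethylsilyl)oxy]chroman-3-yl 3,4,5-tris(benzyloxy)benzoate | O=C(O[C@@H]1[C@@H](c2ccc(OCc3ccccc3)c(OCc3ccccc3)c2)Oc2cc(OCc3ccccc3)cc(OCc3ccccc3)c2[C@@H]1O[Si](CC)(CC)CC)c1cc(OCc2ccccc2)c(OCc2ccccc2)c(OCc2ccccc2)c1
F5 | step 5 | (2R,3R,4S)-2-(3,4-dihydroxyphenyl)-5,7-dihydroxy-4-[(triethylsilyl)oxy]chroman-3-yl 3,4,5-trihydroxybenzoate | O=C(O[C@@H]1[C@@H](c2ccc(O)c(O)c2)Oc2cc(O)cc(O)c2[C@@H]1O[Si](CC)(CC)CC)c1cc(O)c(O)c(O)c1
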